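**Retrosynthetic overview**
1. Ring A (the natural lactone) and C6 are made last, in one step, by a ligand-controlled copper-catalysed vinylogous aldol-lactonisation of methyl but-3-enoate on a masked Z-enal. Only an acetal hydrolysis follows.
2. The masked Z-enal is the lactol of a template dihydropyranone (ring B). Its endocyclic cis olefin becomes C1'=C2' (Z) and its carbonyl carbon becomes C6, so no alkyne reduction, no Wittig reaction and no acrylate closure of ring A is needed.
3. C8' and the styrene come from cross-metathesis with racemic 1-phenylprop-2-en-1-ol. A Re2O7 1,3-transposition, trapped as the all-equatorial dioxane (ring C), then relays C6' to C8' under thermodynamic control.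
4. C4' and C6' (anti) are set together by one two-directional iridium-catalysed double allylation of propane-1,3-diol. Mono-acryloylation and ring-closing metathesis then break the C2 symmetry.
5. Ring order: B formed, C formed, B opened, A formed, C removed.

Locants: lactone O1, C2 to C6; side chain C1' to C10'. The target is 6R, 1'Z, 4'S, 6'R, 8'R, 9'E, with 4',6'-anti and 6',8'-syn diols.
Assumption: in steps 1 and 7 the ligand antipode written is taken to give the drawn configuration; if the sense of induction is the opposite, the mirror-image ligand is used and nothing else changes.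

**Step 1**
Reactants: 1 propane-1,3-diol; 2 allyl acetate
Product: 6 (4S,6S)-nona-1,8-diene-4,6-diol, via 3-hydroxypropanal 3 (not isolated), via mono-allyl diol 4 (not isolated), via hydroxy-aldehyde 5 (not isolated)
Conditions: [Ir(cod)Cl]2 (5 mol %), (S)-Cl,MeO-BIPHEP (10 mol %), 4-chloro-3-nitrobenzoic acid (20 mol %), Cs2CO3 (40 mol %), 2 (10 equiv), 1,4-dioxane, 90 °C, 72 h
Reagents that add atoms: allyl acetate (2), C=CCOC(C)=O
Why: Krische two-directional transfer-hydrogenative carbonyl allylation: the cyclometalated pi-allyl iridium C,O-benzoate formed in situ dehydrogenates each primary alcohol to the aldehyde (3, then 5) and allylates it under ligand control, so C4' and C6' are both set S (anti, C2-symmetric) in one operation, and the minor enantiomer of 4 is diverted into the separable meso diastereomer, which raises the ee of 6 (Horeau amplification).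

**Step 2**
Reactants: 6 (4S,6S)-nona-1,8-diene-4,6-diol; 7 acryloyl chloride
Product: 8 (4S,6S)-6-hydroxynona-1,8-dien-4-yl prop-2-enoate
Conditions: 7 (0.9 equiv, slow addition), iPr2NEt, CH2Cl2, −78 to −20 °C; recovered 6 recycled
Reagents that add atoms: acryloyl chloride (7), C=CC(=O)Cl
Why: Statistical mono-O-acylation of a C2-symmetric diol: the two hydroxyls are homotopic, so only one mono-ester exists, 1,3-acyl migration is degenerate, no stereocentre is touched, and the under-charge of 7 keeps the bis-acrylate small.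

**Step 3**
Reactants: 8 (4S,6S)-6-hydroxynona-1,8-dien-4-yl prop-2-enoate
Product: 9 (6S)-6-[(2S)-2-hydroxypent-4-en-1-yl]-5,6-dihydro-2H-pyran-2-one
Conditions: second-generation Hoveyda–Grubbs catalyst (5 mol %), ethylene (1 atm), CH2Cl2 (5 mM), 40 °C
Reagents that add atoms: none
Why: Ring-closing metathesis to the alpha,beta-unsaturated delta-lactone (template ring B): the six-membered ring can hold only a cis olefin, which is the future C1'=C2' Z-olefin, the enoate product is inert to further metathesis whereas any cycloheptene from the two allyl groups is re-opened under ethylene (ring-rearrangement metathesis) and funnels to 9, and the acyl group now masks the C4' oxygen.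

**Step 4**
Reactants: 9 (6S)-6-[(2S)-2-hydroxypent-4-en-1-yl]-5,6-dihydro-2H-pyran-2-one; 10 1-phenylprop-2-en-1-ol (racemic)
Product: 11 (6S)-6-[(2S,4E)-2,6-dihydroxy-6-phenylhex-4-en-1-yl]-5,6-dihydro-2H-pyran-2-one (both benzylic epimers)
Conditions: 10 (3 equiv), second-generation Hoveyda–Grubbs catalyst (5 mol %), CH2Cl2 (0.2 M), 40 °C
Reagents that add atoms: 1-phenylprop-2-en-1-ol (10), C=CC(O)c1ccccc1
Why: Olefin cross-metathesis of an unhindered terminal olefin with an excess of a secondary allylic alcohol gives the E-disubstituted olefin, the electron-poor lactone olefin does not take part, and neither the benzylic configuration nor the olefin geometry matters because both are erased in step 5.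

**Step 5**
Reactants: 11 (6S)-6-[(2S,4E)-2,6-dihydroxy-6-phenylhex-4-en-1-yl]-5,6-dihydro-2H-pyran-2-one; 12 4-methoxybenzaldehyde dimethyl acetal
Product: 14 (6S)-6-{[(2R,4R,6R)-2-(4-methoxyphenyl)-6-[(E)-2-phenylethenyl]-1,3-dioxan-4-yl]methyl}-5,6-dihydro-2H-pyran-2-one, via transposed cinnamyl-type diol 13 (not isolated)
Conditions: Re2O7 (5 mol %), CH2Cl2, 0 °C, 15 min; then 12 (1.5 equiv), 0 °C to rt
Reagents that add atoms: 4-methoxybenzaldehyde dimethyl acetal (12), COC(OC)c1ccc(OC)cc1
Why: Rhenium-oxo-catalysed 1,3-allylic alcohol transposition with acetal trapping: perrhenate esters move the hydroxyl from C10' to C8' (driven by styrene conjugation) and epimerise C8' through the cinnamyl-type ion pair, while only the 6',8'-syn diol closes to the all-equatorial 2,4,6-cis-dioxane, so thermodynamic control relays the fixed C6' centre to C8' (R); the acylated C4' oxygen cannot form a tetrahydropyran, and adding 12 only after the transposition avoids a Prins cyclisation.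

**Step 6**
Reactants: 14 acetal-protected template lactone
Product: 15 (6S)-6-{[(2R,4R,6R)-2-(4-methoxyphenyl)-6-[(E)-2-phenylethenyl]-1,3-dioxan-4-yl]methyl}-5,6-dihydro-2H-pyran-2-ol (anomer mixture)
Conditions: iBu2AlH (1.15 equiv), CH2Cl2, −78 °C; aq. potassium sodium tartrate
Reagents that add atoms: none
Why: Partial lactone reduction with one equivalent of iBu2AlH stops at the tetrahedral aluminium lactolate at −78 °C, goes 1,2 on the enoate, leaves the aryl acetal and the styrene alone, and the ring keeps the olefin cis.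

**Step 7**
Reactants: 15 unsaturated lactol; 16 methyl but-3-enoate
Product: 19 (6R)-6-[(1Z,4S)-4-hydroxy-5-[(2R,4R,6R)-2-(4-methoxyphenyl)-6-[(E)-2-phenylethenyl]-1,3-dioxan-4-yl]pent-1-en-1-yl]-5,6-dihydro-2H-pyran-2-one, via open-chain Z-hydroxyenal 17 (not isolated), via Z-enoate aldol adduct 18 (not isolated)
Conditions: 16 (2 equiv), Cu(MeCN)4PF6 (10 mol %), (R)-DTBM-SEGPHOS (11 mol %), 2-tert-butyl-1,1,3,3-tetramethylguanidine (10 mol %), THF, −20 °C
Reagents that add atoms: methyl but-3-enoate (16), C=CCC(=O)OC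
Why: Proposed new method: the closest known reaction type is the monovalent-copper/bisphosphine-catalysed direct vinylogous aldol-lactonisation of beta,gamma-unsaturated esters with free aldehydes, enals included; here the aldehyde is supplied by ring-chain tautomerism of lactol 15 to 17 (the same opening that lets such lactols undergo Wittig and Grignard reactions with retention of the Z-olefin, and helped here by formation of the copper lactolate), the s-cis copper dienolate attacks through its gamma-carbon on one aldehyde face under ligand control to set C6 as R, the Z-enoate alkoxide 18 lactonises irreversibly to ring A and so drains the equilibrium, the proton-shuttling catalysis tolerates the free C4' hydroxyl (which could only close a ten-membered ring), and a non-nucleophilic base at low temperature limits Z to E leakage.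

**Step 8**
Reactants: 19 acetal-protected target
Product: 20 (6R)-6-[(1Z,4S,6R,8R,9E)-4,6,8-trihydroxy-10-phenyldeca-1,9-dien-1-yl]-5,6-dihydro-2H-pyran-2-one
Conditions: AcOH/THF/H2O (3:1:1), 23 °C
Reagents that add atoms: none
Why: Acid hydrolysis of a p-methoxybenzylidene acetal: the anisyl-stabilised oxocarbenium ion forms far faster than a C8' cinnamyl cation, so the acetal is lost at room temperature without C8' epimerisation, tetrahydropyran formation from the C4' hydroxyl or damage to the lactone.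

**Compound list**
1 | propane-1,3-diol | OCCCO | starting material
2 | allyl acetate | C=CCOC(C)=O | starting material
3 | 3-hydroxypropanal (formed and consumed in step 1) | O=CCCO | intermediate
4 | (3S)-hex-5-ene-1,3-diol (formed and consumed in step 1) | C=CC[C@H](O)CCO | intermediate
5 | (3S)-3-hydroxyhex-5-enal (formed and consumed in step 1) | C=CC[C@H](O)CC=O | intermediate
6 | (4S,6S)-nona-1,8-diene-4,6-diol | C=CC[C@H](O)C[C@@H](O)CC=C | intermediate
7 | acryloyl chloride | C=CC(=O)Cl | starting material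
8 | (4S,6S)-6-hydroxynona-1,8-dien-4-yl prop-2-enoate | C=CC[C@H](OC(=O)C=C)C[C@@H](O)CC=C | intermediate
9 | (6S)-6-[(2S)-2-hydroxypent-4-en-1-yl]-5,6-dihydro-2H-pyran-2-one | O=C1C=CC[C@@H](C[C@@H](O)CC=C)O1 | intermediate
10 | 1-phenylprop-2-en-1-ol (racemic) | C=CC(O)c1ccccc1 | starting material
11 | (6S)-6-[(2S,4E)-2,6-dihydroxy-6-phenylhex-4-en-1-yl]-5,6-dihydro-2H-pyran-2-one (both benzylic epimers) | O=C1C=CC[C@@H](C[C@@H](O)C/C=C/C(O)c2ccccc2)O1 | intermediate
12 | 4-methoxybenzaldehyde dimethyl acetal | COC(OC)c1ccc(OC)cc1 | starting material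
13 | (6S)-6-[(2S,5E)-2,4-dihydroxy-6-phenylhex-5-en-1-yl]-5,6-dihydro-2H-pyran-2-one (equilibrating C8' epimers, formed and consumed in step 5) | O=C1C=CC[C@@H](C[C@@H](O)CC(O)/C=C/c2ccccc2)O1 | intermediate
14 | (6S)-6-{[(2R,4R,6R)-2-(4-methoxyphenyl)-6-[(E)-2-phenylethenyl]-1,3-dioxan-4-yl]methyl}-5,6-dihydro-2H-pyran-2-one | O=C1C=CC[C@@H](C[C@@H]2C[C@H](/C=C/c3ccccc3)O[C@H](c3ccc(OC)cc3)O2)O1 | intermediate
15 | (6S)-6-{[(2R,4R,6R)-2-(4-methoxyphenyl)-6-[(E)-2-phenylethenyl]-1,3-dioxan-4-yl]methyl}-5,6-dihydro-2H-pyran-2-ol (anomer mixture) | OC1C=CC[C@@H](C[C@@H]2C[C@H](/C=C/c3ccccc3)O[C@H](c3ccc(OC)cc3)O2)O1 | intermediate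
16 | methyl but-3-enoate | C=CCC(=O)OC | starting material
17 | (2Z,5S)-5-hydroxy-6-[(2R,4R,6R)-2-(4-methoxyphenyl)-6-[(E)-2-phenylethenyl]-1,3-dioxan-4-yl]hex-2-enal (formed and consumed in step 7) | O=C/C=C\C[C@H](O)C[C@@H]1C[C@H](/C=C/c2ccccc2)O[C@H](c2ccc(OC)cc2)O1 | intermediate
18 | methyl (2Z,5R,6Z,9S)-5,9-dihydroxy-10-[(2R,4R,6R)-2-(4-methoxyphenyl)-6-[(E)-2-phenylethenyl]-1,3-dioxan-4-yl]deca-2,6-dienoate (formed and consumed in step 7) | COC(=O)/C=C\C[C@@H](O)/C=C\C[C@H](O)C[C@@H]1C[C@H](/C=C/c2ccccc2)O[C@H](c2ccc(OC)cc2)O1 | intermediate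
19 | (6R)-6-[(1Z,4S)-4-hydroxy-5-[(2R,4R,6R)-2-(4-methoxyphenyl)-6-[(E)-2-phenylethenyl]-1,3-dioxan-4-yl]pent-1-en-1-yl]-5,6-dihydro-2H-pyran-2-one | O=C1C=CC[C@H](/C=C\C[C@H](O)C[C@@H]2C[C@H](/C=C/c3ccccc3)O[C@H](c3ccc(OC)cc3)O2)O1 | intermediate
20 | (6R)-6-[(1Z,4S,6R,8R,9E)-4,6,8-trihydroxy-10-phenyldeca-1,9-dien-1-yl]-5,6-dihydro-2H-pyran-2-one | O=C1C=CC[C@H](/C=C\C[C@H](O)C[C@@H](O)C[C@@H](O)/C=C/c2ccccc2)O1 | target

**Step count**
Total step count: 8. Longest linear sequence: 8 steps, from 1 to 20.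

**Three steps most likely to fail**

Step 7 carries the highest risk. The open form 17 may be too dilute, any Z to E leakage would be amplified because the E-enal cannot re-close, and alpha-aldol addition may compete. The fallback replaces the catalytic annulation by reagent-controlled allylboration on a discrete, protected enal. It sets out from 14 and comes back to the route at 20.
- Lactone 14 is opened with Me(MeO)NH·HCl and iPrMgCl (THF, −20 °C) to the Z-hydroxy Weinreb amide F1.
- Et3SiOTf and 2,6-lutidine give the triethylsilyl ether F2.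
- iBu2AlH (−78 °C) gives the free Z-enal F3.
- (+)-B-allyldiisopinocampheylborane from (−)-alpha-pinene (Et2O, −78 °C, then oxidative work-up) gives the 6R homoallylic alcohol F4.
- Compound 7 with iPr2NEt gives the acrylate F5.
- Second-generation Grubbs catalyst (CH2Cl2, 40 °C) closes ring A to the silyl-protected lactone F6.
- The aqueous acetic acid of step 8 removes the silyl ether and the acetal together to give 20.

Step 5 may fail in two ways. The cinnamyl-type cation may eliminate to the phenyl diene, or the C8' equilibration may stay incomplete. The fallback separates the transposition from the stereocontrol and sets C8' by chelation-controlled hydride delivery. It sets out from 11 and comes back at 14.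
- Compound 11 is only transposed with Ph3SiOReO3 (2 mol %, Et2O, −40 to 0 °C), and 13 is isolated as its C8' epimer mixture.
- MnO2 (CH2Cl2) oxidises only the cinnamyl-type alcohol to the beta-hydroxy styryl enone F7.
- Narasaka–Prasad reduction (Et2BOMe, NaBH4, THF/MeOH, −78 °C) gives the 6',8'-syn diol F8.
- Compound 12 with pyridinium p-toluenesulfonate (CH2Cl2) closes F8 to 14.

Step 3 may give cycloheptene or oligomers if these outrun the acrylate closure and fail to funnel back. The fallback builds ring B by olefination instead of metathesis. It sets out from 6 and comes back at 9.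
- Compound 6 is tied up with 2,2-dimethoxypropane and pyridinium p-toluenesulfonate as the trans-acetonide F9.
- One of its two homotopic allyl groups is cleaved (O3, about 0.5 equiv, CH2Cl2, −78 °C, then PPh3; recovered F9 recycled) to the mono-aldehyde F10.
- Still–Gennari olefination with (CF3CH2O)2P(O)CH2CO2Me, KN(SiMe3)2 and 18-crown-6 (THF, −78 °C) gives the Z-enoate F11.
- 80 % aqueous AcOH at 40 °C removes the acetonide, and the C4' hydroxyl then lactonises onto the Z-enoate to give 9.

**Further compounds**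
F1 | step 7 | (2Z,5S)-5-hydroxy-N-methoxy-N-methyl-6-[(2R,4R,6R)-2-(4-methoxyphenyl)-6-[(E)-2-phenylethenyl]-1,3-dioxan-4-yl]hex-2-enamide | CON(C)C(=O)/C=C\C[C@H](O)C[C@@H]1C[C@H](/C=C/c2ccccc2)O[C@H](c2ccc(OC)cc2)O1
F2 | step 7 | (2Z,5S)-N-methoxy-6-[(2R,4S,6R)-2-(4-methoxyphenyl)-6-[(E)-2-phenylethenyl]-1,3-dioxan-4-yl]-N-methyl-5-(triethylsilyloxy)hex-2-enamide | CON(C)C(=O)/C=C\C[C@H](O[Si](CC)(CC)CC)C[C@@H]1C[C@H](/C=C/c2ccccc2)O[C@H](c2ccc(OC)cc2)O1
F3 | step 7 | (2Z,5S)-6-[(2R,4S,6R)-2-(4-methoxyphenyl)-6-[(E)-2-phenylethenyl]-1,3-dioxan-4-yl]-5-(triethylsilyloxy)hex-2-enal | O=C/C=C\C[C@H](O[Si](CC)(CC)CC)C[C@@H]1C[C@H](/C=C/c2ccccc2)O[C@H](c2ccc(OC)cc2)O1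
F4 | step 7 | (4R,5Z,8S)-9-[(2R,4S,6R)-2-(4-methoxyphenyl)-6-[(E)-2-phenylethenyl]-1,3-dioxan-4-yl]-8-(triethylsilyloxy)nona-1,5-dien-4-ol | C=CC[C@@H](O)/C=C\C[C@H](O[Si](CC)(CC)CC)C[C@@H]1C[C@H](/C=C/c2ccccc2)O[C@H](c2ccc(OC)cc2)O1
F5 | step 7 | (4R,5Z,8S)-9-[(2R,4S,6R)-2-(4-methoxyphenyl)-6-[(E)-2-phenylethenyl]-1,3-dioxan-4-yl]-8-(triethylsilyloxy)nona-1,5-dien-4-yl prop-2-enoate | C=CC[C@@H](OC(=O)C=C)/C=C\C[C@H](O[Si](CC)(CC)CC)C[C@@H]1C[C@H](/C=C/c2ccccc2)O[C@H](c2ccc(OC)cc2)O1
F6 | step 7 | (6R)-6-[(1Z,4S)-5-[(2R,4S,6R)-2-(4-methoxyphenyl)-6-[(E)-2-phenylethenyl]-1,3-dioxan-4-yl]-4-(triethylsilyloxy)pent-1-en-1-yl]-5,6-dihydro-2H-pyran-2-one | O=C1C=CC[C@H](/C=C\C[C@H](O[Si](CC)(CC)CC)C[C@@H]2C[C@H](/C=C/c3ccccc3)O[C@H](c3ccc(OC)cc3)O2)O1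
F7 | step 5 | (6S)-6-[(2R,5E)-2-hydroxy-4-oxo-6-phenylhex-5-en-1-yl]-5,6-dihydro-2H-pyran-2-one | O=C1C=CC[C@@H](C[C@@H](O)CC(=O)/C=C/c2ccccc2)O1
F8 | step 5 | (6S)-6-[(2S,4R,5E)-2,4-dihydroxy-6-phenylhex-5-en-1-yl]-5,6-dihydro-2H-pyran-2-one | O=C1C=CC[C@@H](C[C@@H](O)C[C@@H](O)/C=C/c2ccccc2)O1
F9 | step 3 | (4S,6S)-2,2-dimethyl-4,6-di(prop-2-en-1-yl)-1,3-dioxane | C=CC[C@H]1C[C@H](CC=C)OC(C)(C)O1
F10 | step 3 | 2-[(4R,6S)-2,2-dimethyl-6-(prop-2-en-1-yl)-1,3-dioxan-4-yl]acetaldehyde | O=CC[C@H]1C[C@H](CC=C)OC(C)(C)O1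
F11 | step 3 | methyl (2Z)-4-[(4S,6S)-2,2-dimethyl-6-(prop-2-en-1-yl)-1,3-dioxan-4-yl]but-2-enoate | COC(=O)/C=C\C[C@H]1C[C@H](CC=C)OC(C)(C)O1
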